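**Retrosynthetic overview**
1. Target 16 ⇐ transannular RCM (C11=C12) of the 15-membered macrolactone 15; the butenolide and the 14-membered carbocycle form together, last.
2. 15 ⇐ key C10–O bond: Rh-catalysed intramolecular addition of the CO2H of seco acid 14 to its terminal allene, which closes the macrolactone first and sets C10.
3. 14 ⇐ allene from a terminal alkyne (Crabbé); C8–C9 by catalytic asymmetric propargylation of methyl enone 11 (sets C8); C6=C7 by cross-metathesis of 9 with methyl vinyl ketone.
4. 9 ⇐ C1–C2 by a new catalytic asymmetric alkenylzinc addition of enynol 6 to isopropyl ketone 3 (sets C1 and the 2E alkene).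
5. 3 ⇐ 3-methylbutan-2-one + methyl 2-(bromomethyl)acrylate; 6 ⇐ TMS-butynone by catalytic asymmetric allylboration (sets C4).

Numbering: C1–C20 above is cembrane numbering (C1 = carbinol carbon bearing isopropyl, C4 and C8 = methyl carbinols, C10 = lactone O–CH, C20 = lactone C=O). Locants in compound names are those of each name.

Assumption: the enantiomer written for DIOP in step 8 is the one expected by analogy to give the stated configuration; if a first run shows the opposite sense, the antipodal catalyst is used and nothing else changes. For Br2-BINOL in steps 2 and 5 and the diol ligand in step 3, a first run of each step settles the choice of enantiomer.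

**Step 1**
Reactants: 1 3-methylbutan-2-one; 2 methyl 2-(bromomethyl)prop-2-enoate
Product: 3 methyl 6-methyl-2-methylidene-5-oxoheptanoate
Conditions: LDA, THF, −78 °C; then 2, −78 → −40 °C
Reagents that add atoms: none
Why: Kinetic (methyl-side) lithium enolate alkylation of an allylic bromide, where SN2 and SN2′ give the same product; no stereocentre is formed.

**Step 2**
Reactants: 4 4-(trimethylsilyl)but-3-yn-2-one
Product: 6 (3R)-3-methylhex-5-en-1-yn-3-ol, via silyl carbinol 5 (not isolated)
Conditions: 2-allyl-1,3,2-dioxaborinane (1.5 eq), 3,3′-Br2-BINOL (4 mol%, enantiomer chosen for the configuration of 5), t-BuOH (2 eq), PhMe, rt; then MeOH, K2CO3 (0.2 eq), rt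
Reagents that add atoms: 2-allyl-1,3,2-dioxaborinane, C=CCB1OCCCO1
Why: Chiral-diol-catalysed asymmetric allylboration of a methyl ynone through a closed six-membered transition state sets the methyl carbinol (R) by catalyst control, and methanolysis then removes the C-silyl group.

**Step 3**
Reactants: 6 (3R)-3-methylhex-5-en-1-yn-3-ol; 3 methyl 6-methyl-2-methylidene-5-oxoheptanoate
Product: 9 methyl (5S,6E,8R)-5,8-dihydroxy-8-methyl-2-methylidene-5-(propan-2-yl)undeca-6,10-dienoate, via alkenylzirconocene 7 (not isolated), via alkenylzinc 8 (not isolated)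
Conditions: 6 (1.5 eq), Cp2Zr(H)Cl (3.0 eq), CH2Cl2, 0 °C → rt; Me2Zn (1.6 eq), PhMe, −78 °C; then 3 (1.0 eq), Ti(OiPr)4 (1.2 eq), trans-1,2-bis(2-hydroxycamphor-10-sulfonamido)cyclohexane ligand [10 mol%, matched diamine/camphor diastereomer, its enantiomer chosen for the (5S) product], PhMe, rt; aq NH4Cl
Reagents that add atoms: none
Why: Proposed new method: syn-hydrozirconation of the terminal alkyne of O-zirconated 6 fixes the E geometry, Zr→Zn exchange with Me2Zn keeps it, and the Ti(IV) bis(sulfonamide)-diolate binds ketone 3 and delivers the alkenyl group to one carbonyl face, with the α-branched isopropyl group taking the place that aryl or alkenyl groups take in known substrates and the linear CH2CH2 chain taking the place of methyl, so that (5S) is set by catalyst control over the remote C8 centre; the closest known reaction is the Ti/bis(sulfonamide)-diol-catalysed asymmetric addition of alkenylzinc reagents (alkyne hydrozirconation, then zinc transmetalation) to aryl methyl ketones and enones, which has not been shown for dialkyl ketones that differ only in α-branching or for alkenylzincs that carry a metal alkoxide.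

**Step 4**
Reactants: 9 methyl (5S,6E,8R)-5,8-dihydroxy-8-methyl-2-methylidene-5-(propan-2-yl)undeca-6,10-dienoate; 10 but-3-en-2-one
Product: 11 methyl (5S,6E,8R,10E)-5,8-dihydroxy-8-methyl-2-methylidene-12-oxo-5-(propan-2-yl)trideca-6,10-dienoate
Conditions: Hoveyda–Grubbs II (5 mol%), 10 (5 eq), CH2Cl2, 40 °C
Reagents that add atoms: none
Why: Olefin cross-metathesis of the only unhindered terminal alkene with an electron-poor partner gives the E-enone, while the 1,1-disubstituted acrylate and the internal alkene between two quaternary carbons do not react.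

**Step 5**
Reactants: 11 methyl (5S,6E,8R,10E)-5,8-dihydroxy-8-methyl-2-methylidene-12-oxo-5-(propan-2-yl)trideca-6,10-dienoate
Product: 12 methyl (5S,6E,8R,10E,12S)-5,8,12-trihydroxy-8,12-dimethyl-2-methylidene-5-(propan-2-yl)pentadeca-6,10-dien-14-ynoate
Conditions: allenylboronic acid pinacol ester (2 eq), 3,3′-Br2-BINOL (10 mol%, enantiomer selected for the (12S) product), t-BuOH (2 eq), PhMe, 40 °C
Reagents that add atoms: allenylboronic acid pinacol ester, C=C=CB1OC(C)(C)C(C)(C)O1
Why: Chiral-diol-catalysed asymmetric propargylation of a methyl ketone with an allenylboronate (SE2′, closed transition state, 1,2-addition to the enone) sets the second methyl carbinol (12S) by catalyst control, the resident centres being too remote to interfere.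

**Step 6**
Reactants: 12 methyl (5S,6E,8R,10E,12S)-5,8,12-trihydroxy-8,12-dimethyl-2-methylidene-5-(propan-2-yl)pentadeca-6,10-dien-14-ynoate
Product: 13 methyl (5S,6E,8R,10E,12S)-5,8,12-trihydroxy-8,12-dimethyl-2-methylidene-5-(propan-2-yl)hexadeca-6,10,14,15-tetraenoate
Conditions: (CH2O)n (2.5 eq), CuI (0.5 eq), Cy2NH (1.8 eq), 1,4-dioxane, 100 °C
Reagents that add atoms: paraformaldehyde (formaldehyde), C=O
Why: Crabbé homologation (Cu-mediated Mannich reaction, then hydride shift and loss of imine) turns the terminal alkyne into the terminal allene one carbon longer; free hydroxyls and the ester are tolerated and no stereocentre is touched.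

**Step 7**
Reactants: 13 methyl (5S,6E,8R,10E,12S)-5,8,12-trihydroxy-8,12-dimethyl-2-methylidene-5-(propan-2-yl)hexadeca-6,10,14,15-tetraenoate
Product: 14 (5S,6E,8R,10E,12S)-5,8,12-trihydroxy-8,12-dimethyl-2-methylidene-5-(propan-2-yl)hexadeca-6,10,14,15-tetraenoic acid
Conditions: LiOH, THF/H2O (3:1), 0 °C → rt; then 1 M HCl to pH 5, 0 °C
Reagents that add atoms: lithium hydroxide, [Li+].[OH-]; water, O
Why: Ester saponification; the mild cold acidification spares the tertiary allylic alcohols, and the acid is used at once to avoid slow δ-lactone formation onto the C5 hydroxyl.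

**Step 8**
Reactants: 14 (5S,6E,8R,10E,12S)-5,8,12-trihydroxy-8,12-dimethyl-2-methylidene-5-(propan-2-yl)hexadeca-6,10,14,15-tetraenoic acid
Product: 15 (6S,7E,9R,11E,13S,15R)-15-ethenyl-6,9,13-trihydroxy-9,13-dimethyl-3-methylidene-6-(propan-2-yl)-1-oxacyclopentadeca-7,11-dien-2-one
Conditions: [Rh(cod)Cl]2 (5 mol%), (S,S)-DIOP (10 mol%), Cs2CO3 (10 mol%), DCE, 2 mM (syringe pump), 60 °C
Reagents that add atoms: none
Why: Rh(I)/DIOP-catalysed hydro-oxycarbonylation of a terminal allene (O–H oxidative addition, hydrometalation to a π-allyl-Rh, carboxylate attack at the substituted terminus) forms the branched allylic C–O bond, closes the 15-membered lactone and sets (15R) by ligand control; only the CO2H reacts, and because the acid is never activated the tertiary hydroxyls cannot lactonise.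

**Step 9**
Reactants: 15 (6S,7E,9R,11E,13S,15R)-15-ethenyl-6,9,13-trihydroxy-9,13-dimethyl-3-methylidene-6-(propan-2-yl)-1-oxacyclopentadeca-7,11-dien-2-one
Product: 16 (1S,2E,4R,6E,8S,10R)-1,4,8-trihydroxycembra-2,6,11-trien-20,10-olide (the target)
Conditions: Grubbs II (10 mol%), PhMe, 1 mM, 80 °C
Reagents that add atoms: none
Why: Transannular ring-closing metathesis between the acrylate methylidene and the vinyl group expels ethene and forms the butenolide, whose C11=C12 bond completes the 14-membered carbocycle; the hindered internal E-alkenes are inert and no stereocentre changes.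

**Compound list**
1 | 3-methylbutan-2-one | CC(=O)C(C)C | starting material
2 | methyl 2-(bromomethyl)prop-2-enoate | COC(=O)C(=C)CBr | starting material
3 | methyl 6-methyl-2-methylidene-5-oxoheptanoate | COC(=O)C(=C)CCC(=O)C(C)C | intermediate
4 | 4-(trimethylsilyl)but-3-yn-2-one | CC(=O)C#C[Si](C)(C)C | starting material
5 | (3R)-3-methyl-1-(trimethylsilyl)hex-5-en-1-yn-3-ol | C[Si](C)(C)C#C[C@](C)(O)CC=C | intermediate
6 | (3R)-3-methylhex-5-en-1-yn-3-ol | C#C[C@](C)(O)CC=C | intermediate
7 | O-zirconated (E)-alkenylzirconocene chloride of 6, Cp2ClZr–CH=CH–C(CH3)(OZrClCp2)–CH2CH=CH2, (3R) (Cp drawn σ-bonded in the SMILES) | C=CC[C@@](C)(O[Zr](Cl)(C1C=CC=C1)C1C=CC=C1)/C=C/[Zr](Cl)(C1C=CC=C1)C1C=CC=C1 | intermediate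
8 | (E)-alkenyl(methyl)zinc, MeZn–CH=CH–C(CH3)(OZrClCp2)–CH2CH=CH2, (3R) | C=CC[C@@](C)(O[Zr](Cl)(C1C=CC=C1)C1C=CC=C1)/C=C/[Zn]C | intermediate
9 | methyl (5S,6E,8R)-5,8-dihydroxy-8-methyl-2-methylidene-5-(propan-2-yl)undeca-6,10-dienoate | COC(=O)C(=C)CC[C@](O)(C(C)C)/C=C/[C@](C)(O)CC=C | intermediate
10 | but-3-en-2-one | CC(=O)C=C | starting material
11 | methyl (5S,6E,8R,10E)-5,8-dihydroxy-8-methyl-2-methylidene-12-oxo-5-(propan-2-yl)trideca-6,10-dienoate | COC(=O)C(=C)CC[C@](O)(C(C)C)/C=C/[C@](C)(O)C/C=C/C(C)=O | intermediate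
12 | methyl (5S,6E,8R,10E,12S)-5,8,12-trihydroxy-8,12-dimethyl-2-methylidene-5-(propan-2-yl)pentadeca-6,10-dien-14-ynoate | COC(=O)C(=C)CC[C@](O)(C(C)C)/C=C/[C@](C)(O)C/C=C/[C@@](C)(O)CC#C | intermediate
13 | methyl (5S,6E,8R,10E,12S)-5,8,12-trihydroxy-8,12-dimethyl-2-methylidene-5-(propan-2-yl)hexadeca-6,10,14,15-tetraenoate | COC(=O)C(=C)CC[C@](O)(C(C)C)/C=C/[C@](C)(O)C/C=C/[C@@](C)(O)CC=C=C | intermediate
14 | (5S,6E,8R,10E,12S)-5,8,12-trihydroxy-8,12-dimethyl-2-methylidene-5-(propan-2-yl)hexadeca-6,10,14,15-tetraenoic acid | OC(=O)C(=C)CC[C@](O)(C(C)C)/C=C/[C@](C)(O)C/C=C/[C@@](C)(O)CC=C=C | intermediate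
15 | (6S,7E,9R,11E,13S,15R)-15-ethenyl-6,9,13-trihydroxy-9,13-dimethyl-3-methylidene-6-(propan-2-yl)-1-oxacyclopentadeca-7,11-dien-2-one | C=C1CC[C@](O)(C(C)C)/C=C/[C@](C)(O)C/C=C/[C@@](C)(O)C[C@H](C=C)OC1=O | intermediate
16 | (1S,2E,4R,6E,8S,10R)-1,4,8-trihydroxycembra-2,6,11-trien-20,10-olide (CHEBI:68873) | CC(C)[C@]1(O)/C=C/[C@](C)(O)C/C=C/[C@@](C)(O)C[C@@H]2C=C(CC1)C(=O)O2 | target

**Step count**
Total: 9 steps (steps 2 and 3 are one-pot operations). Longest linear sequence: 8 steps (4 → 6 → 9 → 11 → 12 → 13 → 14 → 15 → 16).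

**Three steps most likely to fail, with fallbacks**

Step 3 (the new method). The risks are modest face selectivity between isopropyl and the primary chain, competing methyl transfer, and hydrozirconation of the allyl group by excess Cp2Zr(H)Cl. The fallback uses known chemistry and gives up catalyst control at this centre. It sets out from 6 and 3: hydrozirconation of 6 (Cp2Zr(H)Cl, 2 eq) and iodinolysis (I2) give (1E,3R)-1-iodo-3-methylhexa-1,5-dien-3-ol F1. Treatment with t-BuLi (3.1 eq, Et2O, −78 °C) and then anhydrous CeCl3 gives the alkenylcerium reagent, which adds to the ketone of 3 in the presence of the ester without control at the new carbinol. This gives 9 together with its 5-epimer, methyl (5R,6E,8R)-5,8-dihydroxy-8-methyl-2-methylidene-5-(propan-2-yl)undeca-6,10-dienoate F2, in about equal amounts. Because C8 is already fixed the two are diastereomers and are separated by chromatography; the route is rejoined at 9.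

Step 5. The diol-catalysed propargylation has to work on a polyhydroxylated enone ester, where the free hydroxyls may exchange with the boronate and erode rate or selectivity. The fallback sets out from 11 and changes the nucleophile: Cu(I)/bisphosphine catalysis [Cu(II) isobutyrate 5 mol%, BINAP 7 mol% (its enantiomer chosen for F3), LiOtBu, THF, −60 °C] with 4,4,5,5-tetramethyl-2-[3-(trimethylsilyl)prop-2-yn-1-yl]-1,3,2-dioxaborolane proceeds through an allenylcopper species and gives methyl (5S,6E,8R,10E,12S)-5,8,12-trihydroxy-8,12-dimethyl-2-methylidene-5-(propan-2-yl)-15-(trimethylsilyl)pentadeca-6,10-dien-14-ynoate F3. K2CO3 in MeOH removes the silyl group and returns to 12.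

Step 8. The Rh macrolactonisation is run on an α-substituted acrylic acid carrying three free tertiary alcohols; oligomerisation, poor ligand control at C15 and δ-lactone formation of 14 on standing are the concerns. The fallback sets out from 13 and closes the ring by activating the alcohol instead. Intermolecular Rh(I)/(R,R)-DIOP-catalysed addition of benzoic acid to the allene gives methyl (5S,6E,8R,10E,12S,14S)-14-(benzoyloxy)-5,8,12-trihydroxy-8,12-dimethyl-2-methylidene-5-(propan-2-yl)hexadeca-6,10,15-trienoate F4. LiOH cleaves both esters to (5S,6E,8R,10E,12S,14S)-5,8,12,14-tetrahydroxy-8,12-dimethyl-2-methylidene-5-(propan-2-yl)hexadeca-6,10,15-trienoic acid F5. Mitsunobu macrolactonisation (PPh3, DIAD, PhMe, high dilution) closes the ring at the only secondary hydroxyl with inversion and rejoins the route at 15; the tertiary hydroxyls do not react, and since the acid is not activated no δ-lactone can form.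

The transannular RCM of step 9 is the next most exposed step; the macrolactonisation-then-transannular-RCM order is an established way to build cembranolide butenolides.

**Further compounds**
F1 | step 3 | (1E,3R)-1-iodo-3-methylhexa-1,5-dien-3-ol | C=CC[C@@](C)(O)/C=C/I
F2 | step 3 | methyl (5R,6E,8R)-5,8-dihydroxy-8-methyl-2-methylidene-5-(propan-2-yl)undeca-6,10-dienoate | COC(=O)C(=C)CC[C@@](O)(C(C)C)/C=C/[C@](C)(O)CC=C
F3 | step 5 | methyl (5S,6E,8R,10E,12S)-5,8,12-trihydroxy-8,12-dimethyl-2-methylidene-5-(propan-2-yl)-15-(trimethylsilyl)pentadeca-6,10-dien-14-ynoate | COC(=O)C(=C)CC[C@](O)(C(C)C)/C=C/[C@](C)(O)C/C=C/[C@@](C)(O)CC#C[Si](C)(C)C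
F4 | step 8 | methyl (5S,6E,8R,10E,12S,14S)-14-(benzoyloxy)-5,8,12-trihydroxy-8,12-dimethyl-2-methylidene-5-(propan-2-yl)hexadeca-6,10,15-trienoate | COC(=O)C(=C)CC[C@](O)(C(C)C)/C=C/[C@](C)(O)C/C=C/[C@@](C)(O)C[C@@H](C=C)OC(=O)c1ccccc1
F5 | step 8 | (5S,6E,8R,10E,12S,14S)-5,8,12,14-tetrahydroxy-8,12-dimethyl-2-methylidene-5-(propan-2-yl)hexadeca-6,10,15-trienoic acid | OC(=O)C(=C)CC[C@](O)(C(C)C)/C=C/[C@](C)(O)C/C=C/[C@@](C)(O)C[C@H](O)C=C
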